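Readings and results were generated by integration with made-up constants; scatter was added.

**Time first.** In the teal flask you must account for 3.0 d, but its readings stop at 40.0 h.

the same everywhere: gas phase 86 mM (held)
- teal: substrate 2 M; temperature 50 °C; the very flask that is asked about, followed so far
- green: substrate 1 M; temperature 45 °C; run made earlier
- flask: substrate 2.0 M; temperature 50 °C; time 3.0 d

- teal (time / h: target / %): 3.00: 11; 8.00: 18; 20.0: 21; 40.0: 25
- green (time / h: target / %): 1.33: 3; 4.00: 9; 6.00: 10; 10.0: 21

(standard deviation of a reading: 2 percentage points)

- Saturday's: at 3.0 d take out 90% of the target then present, then wait 20 h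
- Friday's: change nothing and wait 20 h more
- Sunday's: at 3.0 d raise the temperature by 25 K, then wait 20 h

- at the start none of the gas is dissolved
- target that was removed still counts
- the earlier runs were read with a standard deviation of 2 percentage points
- on the list of suspects stand: gas phase <-> dissolved gas; substrate + dissolved gas -> target; substrate -> side product; target <-> isomer of the product

1. target, in percent of the substrate first charged, at 3.0 d
2. the option that brings most further target ("none" if no option brings more than 2 percentage points) (Saturday's / Friday's / Sunday's / none)
3. target present, with what was taken out counted in, in percent of the substrate first charged, after Saturday's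
4. target present, with what was taken out counted in, in percent of the substrate first charged, after Friday's

**Bench rule.** A rule of thumb says that a curve is finished after 5 half-lives. To apply it, take the last teal reading, 25%, as the plateau Y, and treat the approach as pseudo-first-order, with the gas held. Integrating dy/dt = (Y − y) ln2/τ gives Y − y = Y·2^(−t/τ), where y is the target and τ is the plateau half-life, the time in which the gap to the plateau halves. The teal reading of 18% at 8.00 h gives τ = 4.36 h, a reading that carries the scatter. By 3.0 d the gap is 2.6 × 10⁻⁴ percentage points, less than the 2 points that counts. So I would commit to about 25% now, and to nothing from Friday's.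

**The border.** The rule covers a flask left alone, and it cannot say what stopped the curve. Saturday's and Sunday's disturb the flask, so I leave both open. Their wait of 20 h is 4.59 half-lives, less than the rule's 5.

**The forecast.** It gives 26% now, 26.5% after Saturday's, 26.5% after Friday's, and none as the best option. Its ground is “The most economical reading is that the substrate is used up, mostly by the competing side reaction”.

**The result.** The teal flask holds 24.2% at 3.0 d. Saturday's gives 34.5% and Friday's 24.2%.

    gas phase ⇌ dissolved gas, rate k1*(csat - [dissolved gas]) (kL = 4.30 h⁻¹)
    substrate + dissolved gas → target (k = 0.690 L mol⁻¹ h⁻¹, Ea = 80.0 kJ mol⁻¹)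
    substrate → side product (k = 0.0580 h⁻¹, Ea = 113 kJ mol⁻¹)
    target ⇌ isomer of the product (K = 0.920, k = 0.110 h⁻¹, Ea = 105 kJ mol⁻¹, ΔH = −54.0 kJ mol⁻¹)
    (constants at 50 °C)

**The reservoir.** Sunday's brings more than Saturday's or Friday's, 14 points against 10 points and 0 points. At 3.0 d the teal flask has 0.025% substrate but 22.2% isomer of the product. In the run without target <-> isomer of the product, Sunday's gain falls to 0.0075 points. Friday's adds 0 points in the teal flask, where the gap reckoned from τ was 2.6 × 10⁻⁴ points. The neighbour flask at 25 °C keeps 63% substrate at 3.0 d, which read as a first-order loss of substrate is a half-life of 107 h, longer than the teal τ of the target gap by a factor of 24.5.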